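**Plan**

1. Retrosynthesis (carotenoid numbering: ring C1–C6, chain C7–C15 then C15'–C8', C8' = CHO). The first cut is the sp–sp2 bond C8–C9, read as retro-addition of the alkyne C8–H across a C9≡C10 triple bond. This gives ring alkyne 7 (C11) and the methyl-capped hexaenynal 18 (C19).
2. 18 is cut at C11=C12 and C11'=C12' (two Horner–Wadsworth–Emmons reactions) to the symmetric C10 dialdehyde 11, C4 phosphonate 10 and C5 phosphono ester 12. 7 is cut at C6–C7 (Sonogashira coupling of the enol triflate of silylated actinol 1).
3. Forward: the cyclohexene ring is bought as actinol, and only its C5=C6 bond and ethynyl group are made (steps 1–4). The chain grows C10 → C15 → C19 and is brought to the aldehyde level (steps 5–9). Step 10 joins the halves without protecting groups and ends the synthesis.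
4. Enabling feature: C9 is the methyl-bearing end atom of the π system that runs from the formyl carbon C8' through six C=C bonds. In the target, C8 and the H on C10 are cis across C9=C10, which is the signature of a syn addition of alkynyl and H across MeC9≡C10. The C7≡C8 bond is shielded by C6 and its neighbours C1 (gem-dimethyl) and C5 (methyl).
5. Stereochemistry: C3 (R) comes unchanged from C4 of (4R,6R)-actinol. The E geometries come from all-E 11 and 12, from two E-selective olefinations, and for C9=C10 from the syn addition of step 10.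

Key step: step 10

Assumption: (4R,6R)-actinol 1, dialdehyde 11 and phosphono ester 12 are taken as purchasable industrial carotenoid building blocks; all polyene steps are run under argon in dim light.

**Step 1**
Reactants: 1 (4R,6R)-4-hydroxy-2,2,6-trimethylcyclohexan-1-one
Product: 2 (4R,6R)-4-[(tert-butyldimethylsilyl)oxy]-2,2,6-trimethylcyclohexan-1-one
Conditions: TBSCl, imidazole, DMF, rt
Reagents that add atoms: tert-butyldimethylsilyl chloride, CC(C)(C)[Si](C)(C)Cl
Why: Imidazole-mediated silyl ether formation on the unhindered secondary alcohol masks the OH before enolisation and leaves the carbinol stereocentre untouched.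

**Step 2**
Reactants: 2 (4R,6R)-4-[(tert-butyldimethylsilyl)oxy]-2,2,6-trimethylcyclohexan-1-one
Product: 4 (4R)-4-[(tert-butyldimethylsilyl)oxy]-2,6,6-trimethylcyclohex-1-en-1-yl trifluoromethanesulfonate, via lithium enolate 3 (not isolated)
Conditions: LiN(iPr)2, THF, −78 °C; then PhNTf2, −78 °C to rt
Reagents that add atoms: N-phenylbis(trifluoromethanesulfonimide), O=S(=O)(N(c1ccccc1)S(=O)(=O)C(F)(F)F)C(F)(F)F
Why: Because C2 is quaternary the ketone can enolise only towards C6, so enol triflate formation (O-sulfonylation of the enolate) should give a single tetrasubstituted regioisomer, erasing the C6 stereocentre on purpose while the silyloxy carbon, γ to the carbonyl, is not affected.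

**Step 3**
Reactants: 4 (4R)-4-[(tert-butyldimethylsilyl)oxy]-2,6,6-trimethylcyclohex-1-en-1-yl trifluoromethanesulfonate; 5 ethynyltrimethylsilane
Product: 6 tert-butyldimethyl({(1R)-3,5,5-trimethyl-4-[(trimethylsilyl)ethynyl]cyclohex-3-en-1-yl}oxy)silane
Conditions: Pd(PPh3)4 (cat.), CuI (cat.), Et3N, DMF, 50 °C
Reagents that add atoms: none
Why: Sonogashira coupling of an enol triflate with a terminal alkyne attaches C7 and C8 to the hindered ring carbon, a reaction type well precedented for 2,6,6-trimethylcyclohexenyl triflates.

**Step 4**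
Reactants: 6 tert-butyldimethyl({(1R)-3,5,5-trimethyl-4-[(trimethylsilyl)ethynyl]cyclohex-3-en-1-yl}oxy)silane
Product: 7 (1R)-4-ethynyl-3,5,5-trimethylcyclohex-3-en-1-ol
Conditions: Bu4NF (excess), THF, 0 °C to rt; H2O work-up
Reagents that add atoms: none
Why: Fluoride desilylation should cleave the C(sp)–SiMe3 and O–Si bonds in one operation, giving the terminal alkyne and the free alcohol without touching the stereocentre.

**Step 5**
Reactants: 8 1-bromobut-2-yne; 9 triethyl phosphite
Product: 10 diethyl but-2-yn-1-ylphosphonate
Conditions: neat, 120 °C, EtBr distilled off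
Reagents that add atoms: none
Why: Michaelis–Arbuzov reaction of a reactive propargylic bromide with a trialkyl phosphite gives the phosphonate with loss of bromoethane.

**Step 6**
Reactants: 11 (2E,4E,6E)-2,7-dimethylocta-2,4,6-trienedial; 12 ethyl (2E)-4-(diethoxyphosphoryl)-2-methylbut-2-enoate
Product: 14 ethyl (2E,4E,6E,8E,10E)-2,6,11-trimethyl-12-oxododeca-2,4,6,8,10-pentaenoate, via lithiated phosphonate 13 (not isolated)
Conditions: 12, LiN(SiMe3)2, THF, −78 °C; added slowly to 11 (3 equiv, excess recovered), −78 to 0 °C
Reagents that add atoms: none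
Why: Horner–Wadsworth–Emmons olefination through the phosphorus-bearing carbon of the stabilised vinylogous anion should form C11'=C12' with E geometry, and inverse addition to excess symmetric dialdehyde should confine the reaction to one formyl group.

**Step 7**
Reactants: 14 ethyl (2E,4E,6E,8E,10E)-2,6,11-trimethyl-12-oxododeca-2,4,6,8,10-pentaenoate; 10 diethyl but-2-yn-1-ylphosphonate
Product: 16 ethyl (2E,4E,6E,8E,10E,12E)-2,6,11-trimethylhexadeca-2,4,6,8,10,12-hexaen-14-ynoate, via lithiated phosphonate 15 (not isolated)
Conditions: 10, LiN(SiMe3)2, THF, −78 °C; then 14, −78 to 0 °C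
Reagents that add atoms: none
Why: Horner–Wadsworth–Emmons olefination with a propargylic phosphonate anion is a standard E-selective enyne synthesis that should form C11=C12, with low temperature holding back propargyl–allenyl isomerisation and the ester left untouched.

**Step 8**
Reactants: 16 ethyl (2E,4E,6E,8E,10E,12E)-2,6,11-trimethylhexadeca-2,4,6,8,10,12-hexaen-14-ynoate
Product: 17 (2E,4E,6E,8E,10E,12E)-2,6,11-trimethylhexadeca-2,4,6,8,10,12-hexaen-14-yn-1-ol
Conditions: iBu2AlH, CH2Cl2, −78 °C; aq. potassium sodium tartrate
Reagents that add atoms: none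
Why: 1,2-Reduction of the conjugated ester by iBu2AlH at low temperature should give the allylic alcohol without hydroalumination of the internal alkyne.

**Step 9**
Reactants: 17 (2E,4E,6E,8E,10E,12E)-2,6,11-trimethylhexadeca-2,4,6,8,10,12-hexaen-14-yn-1-ol
Product: 18 (2E,4E,6E,8E,10E,12E)-2,6,11-trimethylhexadeca-2,4,6,8,10,12-hexaen-14-ynal
Conditions: MnO2 (activated), CH2Cl2, rt
Reagents that add atoms: none
Why: Allylic oxidation with MnO2 should convert the polyenylic primary alcohol chemoselectively into the aldehyde without touching the alkyne or the chain geometry.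

**Step 10**
Reactants: 7 (1R)-4-ethynyl-3,5,5-trimethylcyclohex-3-en-1-ol; 18 (2E,4E,6E,8E,10E,12E)-2,6,11-trimethylhexadeca-2,4,6,8,10,12-hexaen-14-ynal
Product: 19 (2E,4E,6E,8E,10E,12E,14E)-17-[(4R)-4-hydroxy-2,6,6-trimethylcyclohex-1-en-1-yl]-2,6,11,15-tetramethylheptadeca-2,4,6,8,10,12,14-heptaen-16-ynal
Conditions: 7 (1.3 equiv), Pd(OAc)2 (5 mol %), tris(2,6-dimethoxyphenyl)phosphine (5 mol %), degassed THF, rt, dark
Reagents that add atoms: none
Why: Proposed new method: Pd(OAc)2 and the electron-rich phosphine should turn 7, by acetate-assisted C–H metalation, into an alkynyl complex of divalent palladium that adds syn across C9≡C10 of 18 (C8 to C9, Pd to C10), after which protonolysis of the C10–Pd bond with retention by AcOH or the next molecule of 7 releases 19 while the metal stays divalent throughout. The closest known reaction type is the palladium-catalysed donor–acceptor alkyne cross-addition (hydroalkynylation) of terminal alkynes to but-2-ynoates, ynones and alkynyl sulfones, which gives (E)-3-methylalk-2-en-4-ynoates; the new element is an acceptor whose triple bond is activated only vinylogously, through six conjugated C=C bonds, by the formyl group. No ring is closed and no stereocentre is formed; the one stereochemical element created, the C9=C10 geometry, is fixed by the syn addition, which places C8 and the incoming H on C10 cis and therefore C8 trans to C11 as the target requires, and C3 is not involved. The step needs C–C bond formation at C9 and not at C10, and three features of 18 point the same way: C9 is the electrophilic position 16 counted from the carbonyl oxygen (the vinylogous β-carbon), it is the end atom of the linear π system where the LUMO coefficient should be large and that on C10 small, and it carries the small methyl group so that palladium goes to the carbon bearing the bulky polyenyl chain. The step also needs chemoselectivity against head-to-tail self-coupling of 7 and against a second addition to the C7≡C8 bond of 19, and both are disfavoured because C7 lies next to the fully substituted ring carbon C6 between the C1 gem-dimethyl and C5 methyl groups. The free C3–OH and the aldehyde should be spectators under these neutral room-temperature conditions, and the reaction is an addition with no by-product.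

**Compound list**

1 | (4R,6R)-4-hydroxy-2,2,6-trimethylcyclohexan-1-one (actinol) | O=C1C(C)(C)C[C@H](O)C[C@H]1C | starting material
2 | (4R,6R)-4-[(tert-butyldimethylsilyl)oxy]-2,2,6-trimethylcyclohexan-1-one | O=C1C(C)(C)C[C@H](O[Si](C)(C)C(C)(C)C)C[C@H]1C | intermediate
3 | lithium (4R)-4-[(tert-butyldimethylsilyl)oxy]-2,6,6-trimethylcyclohex-1-en-1-olate | CC1=C([O-])C(C)(C)C[C@H](O[Si](C)(C)C(C)(C)C)C1.[Li+] | intermediate
4 | (4R)-4-[(tert-butyldimethylsilyl)oxy]-2,6,6-trimethylcyclohex-1-en-1-yl trifluoromethanesulfonate | CC1=C(OS(=O)(=O)C(F)(F)F)C(C)(C)C[C@H](O[Si](C)(C)C(C)(C)C)C1 | intermediate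
5 | ethynyltrimethylsilane | C#C[Si](C)(C)C | starting material
6 | tert-butyldimethyl({(1R)-3,5,5-trimethyl-4-[(trimethylsilyl)ethynyl]cyclohex-3-en-1-yl}oxy)silane | CC1=C(C#C[Si](C)(C)C)C(C)(C)C[C@H](O[Si](C)(C)C(C)(C)C)C1 | intermediate
7 | (1R)-4-ethynyl-3,5,5-trimethylcyclohex-3-en-1-ol | CC1=C(C#C)C(C)(C)C[C@H](O)C1 | intermediate
8 | 1-bromobut-2-yne | CC#CCBr | starting material
9 | triethyl phosphite | CCOP(OCC)OCC | starting material
10 | diethyl but-2-yn-1-ylphosphonate | CC#CCP(=O)(OCC)OCC | intermediate
11 | (2E,4E,6E)-2,7-dimethylocta-2,4,6-trienedial | O=C/C(C)=C/C=C/C=C(\C)C=O | starting material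
12 | ethyl (2E)-4-(diethoxyphosphoryl)-2-methylbut-2-enoate | CCOC(=O)/C(C)=C/CP(=O)(OCC)OCC | starting material
13 | lithium salt of phosphonate 12 deprotonated at the phosphorus-bearing carbon | CCOC(=O)/C(C)=C/[CH-]P(=O)(OCC)OCC.[Li+] | intermediate
14 | ethyl (2E,4E,6E,8E,10E)-2,6,11-trimethyl-12-oxododeca-2,4,6,8,10-pentaenoate | O=C/C(C)=C/C=C/C=C(C)/C=C/C=C(\C)C(=O)OCC | intermediate
15 | lithium salt of phosphonate 10 deprotonated at the phosphorus-bearing carbon | CC#C[CH-]P(=O)(OCC)OCC.[Li+] | intermediate
16 | ethyl (2E,4E,6E,8E,10E,12E)-2,6,11-trimethylhexadeca-2,4,6,8,10,12-hexaen-14-ynoate | CC#C/C=C/C(C)=C/C=C/C=C(C)/C=C/C=C(\C)C(=O)OCC | intermediate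
17 | (2E,4E,6E,8E,10E,12E)-2,6,11-trimethylhexadeca-2,4,6,8,10,12-hexaen-14-yn-1-ol | CC#C/C=C/C(C)=C/C=C/C=C(C)/C=C/C=C(\C)CO | intermediate
18 | (2E,4E,6E,8E,10E,12E)-2,6,11-trimethylhexadeca-2,4,6,8,10,12-hexaen-14-ynal | CC#C/C=C/C(C)=C/C=C/C=C(C)/C=C/C=C(\C)C=O | intermediate
19 | (2E,4E,6E,8E,10E,12E,14E)-17-[(4R)-4-hydroxy-2,6,6-trimethylcyclohex-1-en-1-yl]-2,6,11,15-tetramethylheptadeca-2,4,6,8,10,12,14-heptaen-16-ynal | CC1=C(C#C/C(C)=C/C=C/C(C)=C/C=C/C=C(C)/C=C/C=C(\C)C=O)C(C)(C)C[C@H](O)C1 | target

**Step count**

Total: 10 steps. Longest linear sequence: 5 steps (1 → 2 → 4 → 6 → 7 → 19, or 11 → 14 → 16 → 17 → 18 → 19).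

**Steps most likely to fail**

Step 10 (Proposed new method). Carbopalladation of the only vinylogously activated C9≡C10 bond may be too slow, so that catalyst decay or self-coupling of 7 takes over. The extended palladium dienolate may also be protonated at a remote carbon, giving vinylallene isomers.

Step 7. The lithiated propargylic phosphonate may equilibrate to its allenyl form, and the olefination may lose E selectivity. The fallback sets out from 14 and returns at 16. Takai iodo-olefination of the formyl group (CHI3, CrCl2, THF, 0 °C; the ester is inert) should give the E-vinyl iodide ethyl (2E,4E,6E,8E,10E,12E)-13-iodo-2,6,11-trimethyltrideca-2,4,6,8,10,12-hexaenoate F1. Sonogashira coupling of F1 with propyne (Pd(PPh3)4, CuI, Et3N, THF, rt) then gives 16, so that the geometry comes from the iodo-olefination and the alkyne from a cross-coupling.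

Step 6. Both formyl groups of the C2-symmetric dialdehyde may be olefinated, which wastes the phosphonate statistically, and the 2E geometry of the phosphonate-derived enoate may erode. The fallback sets out from 11 and returns at 14. Mono-acetalisation of 11 with 2,2-dimethylpropane-1,3-diol (cat. TsOH, toluene; dialdehyde and bis-acetal re-equilibrated and recycled) gives (2E,4E,6E)-7-(5,5-dimethyl-1,3-dioxan-2-yl)-2-methylocta-2,4,6-trienal F2. Its single formyl group is olefinated with 13 (from 12 and LiN(SiMe3)2) to give ethyl (2E,4E,6E,8E,10E)-11-(5,5-dimethyl-1,3-dioxan-2-yl)-2,6-dimethyldodeca-2,4,6,8,10-pentaenoate F3. Dilute aqueous H2SO4 in THF unmasks the aldehyde and gives 14.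

**Further compounds**

F1 | step 7 | ethyl (2E,4E,6E,8E,10E,12E)-13-iodo-2,6,11-trimethyltrideca-2,4,6,8,10,12-hexaenoate | I/C=C/C(C)=C/C=C/C=C(C)/C=C/C=C(\C)C(=O)OCC
F2 | step 6 | (2E,4E,6E)-7-(5,5-dimethyl-1,3-dioxan-2-yl)-2-methylocta-2,4,6-trienal | O=C/C(C)=C/C=C/C=C(\C)C1OCC(C)(C)CO1
F3 | step 6 | ethyl (2E,4E,6E,8E,10E)-11-(5,5-dimethyl-1,3-dioxan-2-yl)-2,6-dimethyldodeca-2,4,6,8,10-pentaenoate | CC1(C)COC(/C(C)=C/C=C/C=C(C)/C=C/C=C(\C)C(=O)OCC)OC1
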